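**Retrosynthetic overview**

1. The strategy rests on the three butyryl-bearing ring carbons: in each terminal 4,4-dimethyl trione ring the one ring carbon without a bridge or methyl groups, and the sixth carbon of the central benzene-1,3,5-triol ring. Each lies between two oxygen-bearing carbons and is nucleophilic, so it can be iodinated and then acylated with reversed polarity. The three ring–C(=O) and three C(=O)–propyl bonds are cut together, giving a tri-iodide, carbon monoxide and propylzinc bromide.
2. The tri-iodide comes from the acyl-free, perbenzylated trimer skeleton by one threefold electrophilic iodination. The terminal enols are benzylated after the bridges are in place and before any iodine is present.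
3. The two CH2 bridges are cut at the terminal-ring carbons: reductive alkylation of filicinic acid with 2,4,6-tris(benzyloxy)isophthalaldehyde.
4. Filicinic acid comes from 2,4,6-trihydroxyacetophenone (gem-dimethylation, deacetylation); the dialdehyde from phloroglucinol (double formylation, benzylation).
5. No ring is formed in the route. All three carbocycles come from the two phloroglucinol starting materials, and the terminal rings are dearomatised in step 1.

Key step: step 8

Remark (assumption): the target has no stereocentre and is achiral, so no stereocontrol is needed. Enolic compounds are each drawn in one keto–enol tautomer; all tautomers are the same compound. In the protected compounds 14, 15 and 18 the benzyl groups of each terminal ring sit on the two oxygens flanking the ring carbon that is iodinated and then acylated, and the ring ketone lies between the gem-dimethyl carbon and the bridge carbon. Hydrogenolysis of this arrangement gives the same triketone as any other placement.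

**Step 1**
Reactants: 1 2,4,6-trihydroxyacetophenone; 2 iodomethane
Product: 3 acetylfilicinic acid (2-acetyl-3,5-dihydroxy-4,4-dimethylcyclohexa-2,5-dien-1-one)
Conditions: NaOMe (3.5 equiv), MeI (2.2 equiv), MeOH, 0 °C → rt
Reagents that add atoms: iodomethane CI
Why: Alkylative dearomatisation, in which the acylphloroglucinol polyanion is C-methylated twice at the same ring carbon in methanol, the second methylation breaking aromaticity, while the acetyl group occupies one of the other two ring carbons so that a single ring CH remains.

**Step 2**
Reactants: 3 acetylfilicinic acid
Product: 4 filicinic acid (3,5-dihydroxy-4,4-dimethylcyclohexa-2,5-dien-1-one)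
Conditions: 6 M aq. HCl, reflux
Reagents that add atoms: none
Why: Acid-mediated deacylation (retro-Claisen-type cleavage) of the 2-acyl-1,3-dione, in which ipso protonation of the enol carbon and loss of the acetyl group as acetic acid gives the parent trione, the usual way from acylfilicinic acids to filicinic acid.

**Step 3**
Reactants: 5 phloroglucinol; 6 N,N-dimethylformamide
Product: 8 2,4-diformylphloroglucinol (2,4,6-trihydroxyisophthalaldehyde), via bis(iminium) chloride 7 (not isolated)
Conditions: POCl3 (2.2 equiv), DMF (2.4 equiv), 1,4-dioxane, 0 °C → rt; then H2O
Reagents that add atoms: N,N-dimethylformamide CN(C)C=O; water O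
Why: Vilsmeier–Haack formylation, in which the chloroiminium ion attacks two ring carbons of phloroglucinol, each iminium group lowering the reactivity of the ring so that the stoichiometry should stop the reaction at the bis-adduct, which water hydrolyses to the dialdehyde.

**Step 4**
Reactants: 8 2,4-diformylphloroglucinol; 9 benzyl bromide
Product: 10 2,4,6-tris(benzyloxy)isophthalaldehyde
Conditions: BnBr (3.6 equiv), K2CO3 (4 equiv), DMF, 60 °C
Reagents that add atoms: benzyl bromide BrCc1ccccc1
Why: Williamson etherification, in which the two formyl groups make the phenoxides vinylogous carboxylates that should be alkylated on oxygen in a polar aprotic solvent, not on the one free ring carbon.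

**Step 5**
Reactants: 10 2,4,6-tris(benzyloxy)isophthalaldehyde; 4 filicinic acid (6 equiv used, 2 incorporated)
Product: 12 2,2'-{[2,4,6-tris(benzyloxy)-1,3-phenylene]bis(methylene)}bis(3,5-dihydroxy-4,4-dimethylcyclohexa-2,5-dien-1-one), via bis(alkylidene) trione 11 (not isolated)
Conditions: Hantzsch ester (2.4 equiv), L-proline (20 mol%), EtOH–CH2Cl2, rt, slow addition of 10
Reagents that add atoms: none
Why: Organocatalytic three-component reductive alkylation, in which Knoevenagel condensation of each aldehyde (the two arms reacting in turn) with the dione carbon of 4 gives an arylidene trione that the Hantzsch ester should reduce by conjugate hydride transfer faster than a second dione adds, the excess of 4 keeping its second nucleophilic carbon from reacting again.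

**Step 6**
Reactants: 12 bis(filicinylmethyl) tris(benzyloxy)benzene; 13 benzyl alcohol
Product: 14 heptabenzyl trimer skeleton (each terminal ring a 3,5-bis(benzyloxy)-6,6-dimethylcyclohexa-2,4-dien-1-one joined through C2 to the bridge)
Conditions: BnOH (6 equiv), PPh3 (6 equiv), DIAD (6 equiv), THF, 0 °C → rt
Reagents that add atoms: benzyl alcohol OCc1ccccc1
Why: Mitsunobu O-alkylation of the acidic enols, in which the enolate oxygen attacks the benzyloxyphosphonium ion (O-alkylation being the rule for cyclic 1,3-diones), and the two oxygens next to the free ring CH should be alkylated because the third oxygen is shielded between the quaternary carbon and the bridge-bearing carbon, the same arrangement also being the one in which both benzyloxy groups can lie in the ring plane.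

**Step 7**
Reactants: 14 heptabenzyl trimer skeleton
Product: 15 heptabenzyl tri-iodide (iodine on C4 of each terminal dienone ring and on the free carbon of the central ring)
Conditions: NIS (3.3 equiv), TFA (10 mol%), MeCN–CH2Cl2, 0 °C → rt, dark
Reagents that add atoms: N-iodosuccinimide O=C1CCC(=O)N1I
Why: Electrophilic iodination (aromatic substitution on the trialkoxyarene, enol-ether iodination on the dienones), in which each of the three remaining ring CH carbons lies between two benzyloxy-bearing carbons, is the most nucleophilic site of its ring and is the only unsubstituted ring carbon left.

**Step 8**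
Reactants: 15 heptabenzyl tri-iodide; 16 carbon monoxide; 17 propylzinc bromide
Product: 18 heptabenzyl ether of the target (three butanoyl groups in place of the three iodines)
Conditions: CO (10 bar), Pd2(dba)3 (8 mol%), Xantphos (18 mol%), n-PrZnBr (0.5 M in THF, 4.5 equiv, syringe pump over 6 h), THF–NMP, 50 °C
Reagents that add atoms: carbon monoxide [C-]#[O+]; propylzinc bromide CCC[Zn]Br
Why: Proposed new method: palladium(0) inserts into each of the three C–I bonds (two dienyl, one aryl), carbon monoxide inserts to give acylpalladium iodides, propylzinc bromide transmetalates and reductive elimination releases the propyl ketone, so that three ring–carbonyl and three carbonyl–propyl bonds form in one operation. The closest known reaction type is the carbonylative Negishi coupling of aryl and alkenyl iodides with alkylzinc halides, together with carbonylative couplings of di-ortho-substituted aryl iodides; a threefold version on iodides flanked on both sides by alkoxy-bearing carbons has not been shown. No ring is closed and no stereocentre is formed. The step needs selectivity for the ketone over direct propyl coupling and over hydrodeiodination at three crowded sites: the flanking benzyloxy groups should slow transmetalation at the aryl- and alkenylpalladium stage more than they slow CO insertion, which moves the metal one atom away from the crowded carbon. CO pressure, the wide bite angle of Xantphos (fast acyl–alkyl reductive elimination) and slow addition of the zinc reagent support the same pathway. The organozinc halide should leave the hindered ring ketones, the enol ethers, the benzyl ethers and the methylene bridges untouched under these neutral conditions.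

**Step 9**
Reactants: 18 heptabenzyl ether of the target
Product: 19 target CNP0086314.0
Conditions: H2 (1 atm), 10% Pd/C, EtOAc, rt
Reagents that add atoms: none
Why: Catalytic hydrogenolysis of the three benzyl aryl ethers and four benzyl enol ethers under neutral conditions, in which the chelated aryl ketone, the enolised triketone rings and the methylene bridges should not be reduced at one atmosphere, and the freed enols settle into the tautomer in which the target is written.

**Compound list**

1 | 2,4,6-trihydroxyacetophenone | CC(=O)c1c(O)cc(O)cc1O | starting material
2 | iodomethane | CI | starting material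
3 | acetylfilicinic acid | CC(=O)C1=C(O)C(C)(C)C(O)=CC1=O | intermediate
4 | filicinic acid | CC1(C)C(O)=CC(=O)C=C1O | intermediate
5 | phloroglucinol | Oc1cc(O)cc(O)c1 | starting material
6 | N,N-dimethylformamide | CN(C)C=O | starting material
7 | bis(iminium) chloride of phloroglucinol (not isolated) | C[N+](C)=Cc1c(O)cc(O)c(C=[N+](C)C)c1O.[Cl-].[Cl-] | intermediate
8 | 2,4-diformylphloroglucinol | O=Cc1c(O)cc(O)c(C=O)c1O | intermediate
9 | benzyl bromide | BrCc1ccccc1 | starting material
10 | 2,4,6-tris(benzyloxy)isophthalaldehyde | O=Cc1c(OCc2ccccc2)cc(OCc2ccccc2)c(C=O)c1OCc1ccccc1 | intermediate
11 | bis(alkylidene) trione, Knoevenagel adduct of 10 with two molecules of 4 (not isolated; alkene geometry undefined and erased on reduction) | O=C1CC(=O)C(C)(C)C(=O)C1=Cc1c(OCc2ccccc2)cc(OCc2ccccc2)c(C=C2C(=O)CC(=O)C(C)(C)C2=O)c1OCc1ccccc1 | intermediate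
12 | 2,2'-{[2,4,6-tris(benzyloxy)-1,3-phenylene]bis(methylene)}bis(3,5-dihydroxy-4,4-dimethylcyclohexa-2,5-dien-1-one) | O=C1C=C(O)C(C)(C)C(O)=C1Cc1c(OCc2ccccc2)cc(OCc2ccccc2)c(CC2=C(O)C(C)(C)C(O)=CC2=O)c1OCc1ccccc1 | intermediate
13 | benzyl alcohol | OCc1ccccc1 | starting material
14 | heptabenzyl trimer skeleton | O=C1C(Cc2c(OCc3ccccc3)cc(OCc3ccccc3)c(CC3=C(OCc4ccccc4)C=C(OCc4ccccc4)C(C)(C)C3=O)c2OCc2ccccc2)=C(OCc2ccccc2)C=C(OCc2ccccc2)C1(C)C | intermediate
15 | heptabenzyl tri-iodide | O=C1C(Cc2c(OCc3ccccc3)c(I)c(OCc3ccccc3)c(CC3=C(OCc4ccccc4)C(I)=C(OCc4ccccc4)C(C)(C)C3=O)c2OCc2ccccc2)=C(OCc2ccccc2)C(I)=C(OCc2ccccc2)C1(C)C | intermediate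
16 | carbon monoxide | [C-]#[O+] | starting material
17 | propylzinc bromide | CCC[Zn]Br | starting material
18 | heptabenzyl ether of the target | O=C1C(Cc2c(OCc3ccccc3)c(C(=O)CCC)c(OCc3ccccc3)c(CC3=C(OCc4ccccc4)C(C(=O)CCC)=C(OCc4ccccc4)C(C)(C)C3=O)c2OCc2ccccc2)=C(OCc2ccccc2)C(C(=O)CCC)=C(OCc2ccccc2)C1(C)C | intermediate
19 | CNP0086314.0 | CCCC(=O)C1=C(O)C(Cc2c(O)c(CC3=C(O)C(C)(C)C(=O)C(C(=O)CCC)=C3O)c(O)c(C(=O)CCC)c2O)=C(O)C(C)(C)C1=O | target

**Step count and risks**

Total step count: 9. Longest linear sequence: 7 steps (1, 2, 5, 6, 7, 8, 9; the branch 3, 4, 5–9 is equally long).

Steps most likely to fail: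

1. Step 8 (proposed new method). The process at risk is partitioning of the three arylpalladium and dienylpalladium intermediates: direct propyl transfer or hydrodeiodination may outrun CO insertion at one or more of the crowded sites, leaving mixtures of partly acylated products. The fallback uses known chemistry and gives up the late acylation. It sets out from phloroglucinol 5 and iodomethane 2 and returns at the target 19. Phloroglucinol 5 is C-acylated with butanoyl chloride and AlCl3 (Friedel–Crafts) to 2,4,6-trihydroxybutyrophenone F1. Part of F1 is gem-dimethylated with iodomethane 2 and NaOMe in methanol, as in step 1, to butyrylfilicinic acid F2. F1 is then condensed with two equivalents of F2 and aqueous formaldehyde in dilute aqueous alkali, the classical methylene bridging of acylphloroglucinols. This should give 19 directly, to be separated from the homo-bridged dimer of F2.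

2. Step 5. The process at risk is over-reaction of the bifunctional nucleophile: the second dione carbon of an already alkylated filicinic ring may condense with another aldehyde, or a second dione may add to the arylidene before hydride transfer, leading to oligomers; condensation at the hindered, electron-rich aldehyde may also be slow. The fallback sets out from 10 and returns at 12. The dialdehyde 10 is reduced with NaBH4 to [2,4,6-tris(benzyloxy)-1,3-phenylene]dimethanol F3. Under catalytic TsOH in the presence of excess filicinic acid 4, F3 ionises to the trialkoxybenzyl cation, which is trapped at the dione carbon (acid-catalysed dehydrative benzylation of 1,3-dicarbonyl compounds with benzylic alcohols) to give 12.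

3. Step 6. The process at risk is loss of site control in the fourfold alkylation: benzylation at the free ring carbon of the dione, or on the shielded oxygen, would give positional isomers of the enol ethers. The fallback sets out from 12 and returns at 14 without a new compound (F0). In place of alkylating the enol oxygen, 12 is heated with benzyl alcohol 13 and catalytic TsOH in toluene with azeotropic removal of water. Enol ether formation then proceeds by addition of the alcohol to the ring carbonyl carbon and loss of water, so C-benzylation is excluded, and the positional isomers equilibrate to the thermodynamically preferred 14.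

**Further compounds**

F1 | step 8 | 2,4,6-trihydroxybutyrophenone (1-(2,4,6-trihydroxyphenyl)butan-1-one) | CCCC(=O)c1c(O)cc(O)cc1O
F2 | step 8 | butyrylfilicinic acid (2-butanoyl-3,5-dihydroxy-4,4-dimethylcyclohexa-2,5-dien-1-one) | CCCC(=O)C1=C(O)C(C)(C)C(O)=CC1=O
F3 | step 5 | [2,4,6-tris(benzyloxy)-1,3-phenylene]dimethanol | OCc1c(OCc2ccccc2)cc(OCc2ccccc2)c(CO)c1OCc1ccccc1
F0 | step 6 | none | none
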